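**Retrosynthetic overview**

1. Target 11 is a 1,4-benzoquinone with C1=O, C2–OMe, C3–H, C4=O, C5–Me and C6–n-C21H43. The chain is cut between C11 and C12 (counted from its CH3 end) into an undecyl radical from dodecanoic acid 8 and a ring-bound primary C10 radical from an 11-arylundecanoic acid. The two are joined by mixed Kolbe electrolysis.
2. Enabling feature: both carbons of that bond are unbranched CH2 groups flanked by CH2 groups, so each side is a primary, non-stabilised radical that couples at Pt instead of being oxidised further. In addition, ring carbons C1 and C4 of the six-membered ring are para oxygen-bearing carbons, so the ring can be carried as the 1,2,4-trimethoxybenzene 7. The same anode first turns 7 into the quinone bis(dimethyl ketal), and acid work-up then unveils the quinone.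
3. Acid 7 comes from quinone 2 by Ag/persulfate decarboxylative radical alkylation at C6 with monomethyl dodecanedioate 3, then reductive methylation and saponification. Quinone 2 comes from commercial 2-methoxy-5-methylphenol 1 by Teuber oxidation.
4. Ring order: no ring is formed. The only ring, the six-membered carbocycle, is bought with 1 and only changes oxidation level (phenol → quinone → arene → bisketal → quinone).

Key step: step 5

Remark: ring positions are numbered throughout as in the target quinone (C1=O, C2–OMe, C3–H, C4=O, C5–Me, C6–chain).

**Route**

Step 1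
Reactants: 1 2-methoxy-5-methylphenol
Product: 2 2-methoxy-5-methyl-1,4-benzoquinone
Conditions: Fremy's salt (2.2 equiv), KH2PO4 buffer, H2O/acetone, rt
Reagents that add atoms: Fremy's salt (dipotassium nitrosodisulfonate), [O]N(S(=O)(=O)[O-])S(=O)(=O)[O-].[K+].[K+]
Why: Teuber oxidation: hydrogen abstraction gives the phenoxyl radical, a second nitrosodisulfonate adds at the free para carbon (C4) and loss of imidodisulfonate should give the p-quinone, the para position being unsubstituted and more accessible than the methoxy-bearing ortho carbon.

Step 2
Reactants: 2 2-methoxy-5-methyl-1,4-benzoquinone; 3 12-methoxy-12-oxododecanoic acid (monomethyl dodecanedioate)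
Product: 4 methyl 11-(5-methoxy-2-methyl-3,6-dioxocyclohexa-1,4-dien-1-yl)undecanoate
Conditions: AgNO3 (0.2 equiv), (NH4)2S2O8 (1.5 equiv), MeCN/H2O 1:1, 65 °C
Reagents that add atoms: none
Why: Jacobsen–Torssell (Minisci-type) decarboxylative alkylation: Ag(II) formed by persulfate oxidises the carboxylate of 3 to the primary 10-(methoxycarbonyl)decyl radical, which as a nucleophilic radical should add to C6, the only unsubstituted carbon of the electron-poor methyl-bearing C5=C6 bond, rather than to C3 of the donor-substituted C2=C3 enol-ether bond, and oxidation of the adduct radical restores the quinone.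

Step 3
Reactants: 4 methyl 11-(5-methoxy-2-methyl-3,6-dioxocyclohexa-1,4-dien-1-yl)undecanoate
Product: 6 methyl 11-(2,3,5-trimethoxy-6-methylphenyl)undecanoate, via hydroquinone ester 5 (not isolated)
Conditions: Na2S2O4, Et2O/H2O, rt; then Me2SO4, K2CO3, acetone, reflux, Ar
Reagents that add atoms: dimethyl sulfate, COS(=O)(=O)OC
Why: Reductive methylation: dithionite reduces the quinone to the hydroquinone, and both phenols are then O-methylated (Williamson etherification) under argon before re-oxidation can occur, the methyl ester being inert to K2CO3 in acetone.

Step 4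
Reactants: 6 methyl 11-(2,3,5-trimethoxy-6-methylphenyl)undecanoate
Product: 7 11-(2,3,5-trimethoxy-6-methylphenyl)undecanoic acid
Conditions: LiOH·H2O, THF/MeOH/H2O, rt; then 1 M HCl
Reagents that add atoms: lithium hydroxide (its oxygen ends in the CO2H group), [Li+].[OH-]
Why: Saponification (BAc2) of an unhindered methyl ester; the three aryl methyl ethers are not affected.

Step 5
Reactants: 7 11-(2,3,5-trimethoxy-6-methylphenyl)undecanoic acid; 8 dodecanoic acid (lauric acid)
Product: 11 3-henicosyl-5-methoxy-2-methylcyclohexa-2,5-diene-1,4-dione (the target), via bisketal acid 9 (not isolated), via C21 bisketal 10 (not isolated)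
Conditions: undivided cell, smooth Pt anode, Pt cathode, dry MeOH: (i) KOH (1.3 equiv), 0–10 °C, ca. 25 mA cm⁻², 2.5 F mol⁻¹; (ii) add 8 (8 equiv), 45 °C, ca. 0.3 A cm⁻², until slightly alkaline; (iii) concentrate, 2 M HCl/acetone, rt
Reagents that add atoms: methanol, CO (ketal methoxy groups of 9 and 10); water, O (both carbonyl oxygens of 11)
Why: Proposed new method: in alkaline methanol at low current density the 1,2,4-trimethoxyarene, which is oxidised far more easily than a carboxylate, should lose two electrons and take up methanol at the two para OMe-bearing carbons to give the quinone bis(dimethyl ketal) 9 (the established anodic bisketalisation of p-dimethoxyarenes), so the ring is stored as a non-aromatic, oxidation-resistant masked quinone before the Kolbe potential is reached. After the cell is made weakly acidic with excess 8 and the current density is raised, both carboxylates should be discharged at Pt, lose CO2, and the two primary alkyl radicals should combine in the anode layer to form the CH2–CH2 bond between the undecyl group and C10 of the ring-bound chain, giving 10. The closest known reaction is the mixed Kolbe electrolysis of fatty acids, and what is new is running it in tandem, in the same cell, on an acid that carries an anodically generated quinone bisketal. Aqueous acid then hydrolyses both ketals of 10, and the C2 methoxy group survives as the vinylogous ester of 11. No ring is closed and no stereocentre is created. The step needs ring oxidation before decarboxylation (secured by the large gap in oxidation potential and the alkaline first stage), radical coupling rather than Hofer–Moest cation formation (secured by two unbranched RCH2 radicals without α-heteroatoms, smooth Pt, high current density and weakly acidic methanol), and cross- over self-coupling of the ring-bearing acid (secured by the excess of 8, whose own dimer docosane is a hydrocarbon that should separate easily on chromatography).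

**Compound list**

1 | 2-methoxy-5-methylphenol | COc1ccc(C)cc1O | starting material
2 | 2-methoxy-5-methyl-1,4-benzoquinone | COC1=CC(=O)C(C)=CC1=O | intermediate
3 | 12-methoxy-12-oxododecanoic acid (monomethyl dodecanedioate) | COC(=O)CCCCCCCCCCC(=O)O | starting material
4 | methyl 11-(5-methoxy-2-methyl-3,6-dioxocyclohexa-1,4-dien-1-yl)undecanoate | COC(=O)CCCCCCCCCCC1=C(C)C(=O)C=C(OC)C1=O | intermediate
5 | methyl 11-(2,5-dihydroxy-3-methoxy-6-methylphenyl)undecanoate | COC(=O)CCCCCCCCCCc1c(C)c(O)cc(OC)c1O | intermediate (not isolated)
6 | methyl 11-(2,3,5-trimethoxy-6-methylphenyl)undecanoate | COC(=O)CCCCCCCCCCc1c(C)c(OC)cc(OC)c1OC | intermediate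
7 | 11-(2,3,5-trimethoxy-6-methylphenyl)undecanoic acid | OC(=O)CCCCCCCCCCc1c(C)c(OC)cc(OC)c1OC | intermediate
8 | dodecanoic acid (lauric acid) | CCCCCCCCCCCC(=O)O | starting material
9 | 11-(3,3,5,6,6-pentamethoxy-2-methylcyclohexa-1,4-dien-1-yl)undecanoic acid (potassium salt in the cell) | OC(=O)CCCCCCCCCCC1=C(C)C(OC)(OC)C=C(OC)C1(OC)OC | intermediate (not isolated)
10 | 1-henicosyl-3,3,5,6,6-pentamethoxy-2-methylcyclohexa-1,4-diene | CCCCCCCCCCCCCCCCCCCCCC1=C(C)C(OC)(OC)C=C(OC)C1(OC)OC | intermediate (not isolated)
11 | 3-henicosyl-5-methoxy-2-methylcyclohexa-2,5-diene-1,4-dione (2-methoxy-5-methyl-6-henicosyl-1,4-benzoquinone) | CCCCCCCCCCCCCCCCCCCCCC1=C(C)C(=O)C=C(OC)C1=O | target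

**Step count and risks**

Total step count: 5. Longest linear sequence: 5 steps (1 → 2 → 4 → 6 → 7 → 11).

Steps most likely to fail:

1. Step 5 (proposed new method). The bisketal ring may be degraded at the anode during the high-potential Kolbe stage (oxidation of its enol-ether double bond), ring oxidation may be incomplete before decarboxylation starts, or the ring-bearing radical may be lost to disproportionation. Fallback with known chemistry, setting out from 7: esterification with N-hydroxyphthalimide (DIC, DMAP cat., CH2Cl2) should give the redox-active ester 1,3-dioxoisoindolin-2-yl 11-(2,3,5-trimethoxy-6-methylphenyl)undecanoate F1. In parallel, 1-bromoundecane and Mg in THF give undecylmagnesium bromide F2, which is transmetalated with ZnCl2 (0.5 equiv) to diundecylzinc F3. Nickel-catalysed decarboxylative alkyl–alkyl Negishi coupling of F1 with F3 (NiCl2·glyme, 4,4'-di-tert-butyl-2,2'-bipyridine, THF/DMF, rt) should form the same CH2–CH2 bond and give 1-henicosyl-2,3,5-trimethoxy-6-methylbenzene F4. Oxidative demethylation of F4 with ceric ammonium nitrate (MeCN/H2O, 0 °C) comes back to the route at 11.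

2. Step 2. The alkyl radical may add at C3 as well as C6, the product may be alkylated a second time, or the radical may be oxidised by Ag(II) before it adds. Fallback, setting out from 1: O-allylation (allyl bromide, K2CO3, acetone) should give 2-(allyloxy)-1-methoxy-4-methylbenzene F5. Aromatic Claisen rearrangement (N,N-diethylaniline, 200 °C) can only go to the single free ortho carbon and should give 2-allyl-6-methoxy-3-methylphenol F6. Cross-metathesis with methyl dec-9-enoate (Grubbs II, CH2Cl2, 40 °C) should give methyl (E)-11-(2-hydroxy-3-methoxy-6-methylphenyl)undec-9-enoate F7 (any Z isomer is carried along). Hydrogenation (H2, Pd/C, EtOAc) gives methyl 11-(2-hydroxy-3-methoxy-6-methylphenyl)undecanoate F8. Teuber oxidation of F8 with Fremy's salt at the free para position comes back to the route at 4.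

3. Step 1. Oxidation may occur at the methoxy-bearing ortho carbon (o-quinone pathway with loss of methanol), and phenoxyl radicals may couple oxidatively. Fallback, setting out from 1: Elbs persulfate oxidation (K2S2O8, aq. KOH, 10–20 °C) should give potassium 4-hydroxy-5-methoxy-2-methylphenyl sulfate F9. Hydrolysis in hot dilute HCl gives 2-methoxy-5-methylbenzene-1,4-diol F10. Mild oxidation of F10 (FeCl3, aq. EtOH, rt) comes back to the route at 2.

**Further compounds**

F1 | step 5 | 1,3-dioxoisoindolin-2-yl 11-(2,3,5-trimethoxy-6-methylphenyl)undecanoate | O=C(CCCCCCCCCCc1c(C)c(OC)cc(OC)c1OC)ON1C(=O)c2ccccc2C1=O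
F2 | step 5 | undecylmagnesium bromide | CCCCCCCCCCC[Mg]Br
F3 | step 5 | diundecylzinc | CCCCCCCCCCC[Zn]CCCCCCCCCCC
F4 | step 5 | 1-henicosyl-2,3,5-trimethoxy-6-methylbenzene | CCCCCCCCCCCCCCCCCCCCCc1c(C)c(OC)cc(OC)c1OC
F5 | step 2 | 2-(allyloxy)-1-methoxy-4-methylbenzene | C=CCOc1cc(C)ccc1OC
F6 | step 2 | 2-allyl-6-methoxy-3-methylphenol | C=CCc1c(C)ccc(OC)c1O
F7 | step 2 | methyl (E)-11-(2-hydroxy-3-methoxy-6-methylphenyl)undec-9-enoate | COC(=O)CCCCCCC/C=C/Cc1c(C)ccc(OC)c1O
F8 | step 2 | methyl 11-(2-hydroxy-3-methoxy-6-methylphenyl)undecanoate | COC(=O)CCCCCCCCCCc1c(C)ccc(OC)c1O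
F9 | step 1 | potassium 4-hydroxy-5-methoxy-2-methylphenyl sulfate | COc1cc(OS(=O)(=O)[O-])c(C)cc1O.[K+]
F10 | step 1 | 2-methoxy-5-methylbenzene-1,4-diol | COc1cc(O)c(C)cc1O
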